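**Plan**

1. Retrosynthesis: the first cut is the diaryl ether bond between O6 of unit 1 (the 5-hydroxy-7-methoxyflavone, unprimed atoms, 2-aryl ring B) and the para carbon of ring B' of unit 2 (the 5,7-dihydroxyflavone, primed atoms). The second cut opens ring A' of unit 2 at C8'–C8a', C7'–C8', C5'–C6' and C4a'–C5'.
2. Enabling feature: ring A' is a 1,3,5-trioxygenated benzene whose fusion bond C4a'–C8a' is the C5=C6 bond of a 2-aryl-4-pyranone (ring C'). C5'–OH maps onto a ketene carbonyl and C7'–O onto the oxygen-bearing carbon of an ynol ether.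
3. Forward, unit 2: ring C' by Claisen condensation and cyclodehydration, then the diazoketone, then ring A' by Wolff rearrangement and ketene–ethoxyacetylene benzannulation, then exchange of O-ethyl for O-benzyl.
4. Forward, unit 1: ring A from 2,6-dimethoxyhydroquinone, ring C by Baker–Venkataraman rearrangement and cyclodehydration, then release of the 6-OH.
5. Union by Ullmann etherification; one BCl3 step then removes three benzyl groups and the chelated 5-O-methyl group. The target has no stereocentre, so no stereocontrol is required.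

Key step: step 3

Assumption: compounds 1, 2, 8 (as a solution in hexanes), 16 and 18 are purchased.

Remark: bromine is carried on ring B' because a para halogen on a 5,7-dialkoxyflavone is only vinylogously activated and the phenoxide of unit 1 is flanked by two methoxy groups, so copper catalysis is the safer way to the ether. Ethoxyacetylene serves as the ynol ether because both oxygens of ring A' end as free hydroxyls, so O7' only needs a group that BBr3 removes before the benzyl ethers are put on.

**Route**

Step 1
Reactants: 1 1-(4-bromophenyl)butane-1,3-dione; 2 diethyl oxalate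
Product: 5 6-(4-bromophenyl)-4-oxo-4H-pyran-2-carboxylic acid, via triketo ester 3 (not isolated), via pyranone ethyl ester 4 (not isolated)
Conditions: NaOEt (2.2 equiv), EtOH, 0 °C → rt; then conc. HCl, AcOH, reflux
Reagents that add atoms: water, O
Why: Two equivalents of ethoxide allow the oxalate to acylate the terminal methyl group of the β-diketone (crossed Claisen condensation, the bis-enolate of the 2,4,6-trioxo ester being the thermodynamic sink), and hot aqueous acid then cyclodehydrates the 1,3,5-tricarbonyl unit to the 4-pyranone and hydrolyses the ester, the sequence by which chelidonic acid is classically made.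

Step 2
Reactants: 5 6-(4-bromophenyl)-4-oxo-4H-pyran-2-carboxylic acid
Product: 7 2-(4-bromophenyl)-6-(2-diazoacetyl)-4H-pyran-4-one, via acid chloride 6 (not isolated)
Conditions: (COCl)2, cat. DMF, CH2Cl2, rt; then CH2N2 (3 equiv), Et2O/THF, 0 °C
Reagents that add atoms: diazomethane, C=[N+]=[N-]
Why: Acylation of diazomethane by the acid chloride (the first stage of an Arndt–Eistert sequence) should give the diazomethyl ketone, the excess diazomethane consuming the HCl so that no chloromethyl ketone forms, and the 4-pyranone ring is inert to both reagents.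

Step 3
Reactants: 7 2-(4-bromophenyl)-6-(2-diazoacetyl)-4H-pyran-4-one; 8 ethoxyacetylene
Product: 13 2-(4-bromophenyl)-7-ethoxy-5-hydroxy-4H-chromen-4-one, via pyranonylketene 9 (not isolated), via ethoxycyclobutenone 10 (not isolated), via dienylketene 11 (not isolated), via cyclohexadienone 12 (not isolated)
Conditions: 8 (3 equiv), ClCH2CH2Cl (degassed), hν (405 nm LED), rt; then 80 °C
Reagents that add atoms: none
Why: Light of 405 nm should excite only the diazoketone, whose Wolff rearrangement (loss of N2 with 1,2-shift of the pyranonyl group) bonds the former diazo carbon C8' to C8a' and gives ketene 9; the nucleophilic unsubstituted carbon of the ynol ether then attacks the ketene carbonyl carbon (C5'–C6') and the ethoxy-bearing carbon closes onto the ketene α-carbon (C7'–C8') in a (2+2) cycloaddition to 10. On warming, reversible four-electron conrotatory opening of 10 gives dienylketene 11, whose E isomer holds the pyranone C5=C6 bond next to the ketene. Ring A' closes by a thermal six-electron disrotatory electrocyclisation that forms C4a'–C5', and the doubly activated C4a'–H of 12 tautomerises to the chelated 5'-phenol. This is the diazoketone (photochemical Wolff) form of the Danheiser benzannulation, established for aryl, heteroaryl and alkenyl diazomethyl ketones with alkoxy- and siloxyalkynes, the pyranone double bond here taking the part of the alkene or arene bond. No stereocentre is formed; the required regiochemistry (oxygen at C7', hydrogen at C6') follows from the polarisation of the ynol ether, and only one carbon (C4a') flanks C8a', so a single annulation product is possible.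

Step 4
Reactants: 13 2-(4-bromophenyl)-7-ethoxy-5-hydroxy-4H-chromen-4-one
Product: 14 2-(4-bromophenyl)-5,7-dihydroxy-4H-chromen-4-one
Conditions: BBr3 (4 equiv), CH2Cl2, −78 °C → rt; then H2O
Reagents that add atoms: none
Why: BBr3 coordinates the ether oxygen and bromide displaces the ethyl group (Lewis-acid dealkylation of an aryl alkyl ether), while the aryl bromide, the chromone and the phenol should survive.

Step 5
Reactants: 14 2-(4-bromophenyl)-5,7-dihydroxy-4H-chromen-4-one
Product: 15 5,7-bis(benzyloxy)-2-(4-bromophenyl)-4H-chromen-4-one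
Conditions: BnBr (3 equiv), K2CO3, DMF, 70 °C
Reagents that add atoms: benzyl bromide, BrCc1ccccc1
Why: Williamson etherification of both phenols, the chelated 5'-OH needing the warm DMF conditions; benzyl ethers are chosen because they withstand the basic copper coupling and fall to BCl3 at the end.

Step 6
Reactants: 16 2,6-dimethoxyhydroquinone
Product: 17 1-(3,6-dihydroxy-2,4-dimethoxyphenyl)ethan-1-one
Conditions: AcOH, BF3·OEt2, 90 °C; then H2O
Reagents that add atoms: acetic acid, CC(=O)O
Why: Friedel–Crafts C-acetylation of the electron-rich hydroquinone (by way of a Fries-type O-to-C acyl shift under BF3); the two free ring positions are equivalent by symmetry and the acyl group deactivates the ring toward a second acylation.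

Step 7
Reactants: 17 1-(3,6-dihydroxy-2,4-dimethoxyphenyl)ethan-1-one; 18 4-(benzyloxy)benzoic acid
Product: 20 2-acetyl-3,5-dimethoxy-1,4-phenylene bis[4-(benzyloxy)benzoate], via 4-(benzyloxy)benzoyl chloride 19 (not isolated)
Conditions: 18 (2.5 equiv), (COCl)2, cat. DMF, CH2Cl2, rt; then 17, pyridine, cat. DMAP, 0 °C → rt
Reagents that add atoms: none
Why: Acid chloride formation followed by pyridine/DMAP esterification acylates both phenols, the chelated one included; the ester ortho to the acetyl group is the acyl donor for the next step and the other protects the future 6-OH.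

Step 8
Reactants: 20 2-acetyl-3,5-dimethoxy-1,4-phenylene bis[4-(benzyloxy)benzoate]
Product: 22 2-[4-(benzyloxy)phenyl]-5,7-dimethoxy-4-oxo-4H-chromen-6-yl 4-(benzyloxy)benzoate, via 1,3-diketone 21 (not isolated)
Conditions: LiN(SiMe3)2 (3 equiv), THF, −78 °C → rt; then AcOH, cat. H2SO4, 95 °C
Reagents that add atoms: none
Why: Baker–Venkataraman rearrangement, in which the ketone enolate attacks the ortho ester through a six-membered transition state to give the 1,3-diketone, followed by acid cyclodehydration to the flavone; the ester meta to the acyl chain cannot transfer and stays on O6.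

Step 9
Reactants: 22 2-[4-(benzyloxy)phenyl]-5,7-dimethoxy-4-oxo-4H-chromen-6-yl 4-(benzyloxy)benzoate
Product: 23 2-[4-(benzyloxy)phenyl]-6-hydroxy-5,7-dimethoxy-4H-chromen-4-one
Conditions: LiOH (3 equiv), THF/H2O, rt; then aq. HCl
Reagents that add atoms: none
Why: Saponification of the aryl ester, whose phenoxide is a good leaving group, should be fast at room temperature, where hydroxide does not open the flavone ring, and it returns acid 18.

Step 10
Reactants: 15 5,7-bis(benzyloxy)-2-(4-bromophenyl)-4H-chromen-4-one; 23 2-[4-(benzyloxy)phenyl]-6-hydroxy-5,7-dimethoxy-4H-chromen-4-one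
Product: 24 6-{4-[5,7-bis(benzyloxy)-4-oxo-4H-chromen-2-yl]phenoxy}-2-[4-(benzyloxy)phenyl]-5,7-dimethoxy-4H-chromen-4-one
Conditions: CuI (10 mol%), picolinic acid (20 mol%), K3PO4, DMSO, 95 °C, under Ar
Reagents that add atoms: none
Why: Ullmann diaryl ether synthesis under ligand-accelerated catalysis by monovalent copper; the aryl bromide is unhindered and electron-poor (para to the chromone), the phenoxide is electron-rich, and the picolinate ligand tolerates phenols with two ortho substituents.

Step 11
Reactants: 24 6-{4-[5,7-bis(benzyloxy)-4-oxo-4H-chromen-2-yl]phenoxy}-2-[4-(benzyloxy)phenyl]-5,7-dimethoxy-4H-chromen-4-one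
Product: 25 isocryptomerin
Conditions: BCl3 (excess), C6HMe5, CH2Cl2, −78 °C → rt; then H2O
Reagents that add atoms: none
Why: BCl3 cleaves the three benzyl ethers (the benzyl cations being trapped by pentamethylbenzene) and, through a six-membered boron chelate with the C4 carbonyl, the peri 5-O-methyl ether, whereas the unchelated 7-O-methyl group and the diaryl ether should not be attacked under these conditions.

**Compound list**

1 | 1-(4-bromophenyl)butane-1,3-dione | CC(=O)CC(=O)c1ccc(Br)cc1 | starting material
2 | diethyl oxalate | CCOC(=O)C(=O)OCC | starting material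
3 | ethyl 6-(4-bromophenyl)-2,4,6-trioxohexanoate (sodium enolate in the flask, not isolated) | CCOC(=O)C(=O)CC(=O)CC(=O)c1ccc(Br)cc1 | intermediate
4 | ethyl 6-(4-bromophenyl)-4-oxo-4H-pyran-2-carboxylate (not isolated) | CCOC(=O)c1cc(=O)cc(-c2ccc(Br)cc2)o1 | intermediate
5 | 6-(4-bromophenyl)-4-oxo-4H-pyran-2-carboxylic acid | OC(=O)c1cc(=O)cc(-c2ccc(Br)cc2)o1 | intermediate
6 | 6-(4-bromophenyl)-4-oxo-4H-pyran-2-carbonyl chloride (not isolated) | ClC(=O)c1cc(=O)cc(-c2ccc(Br)cc2)o1 | intermediate
7 | 2-(4-bromophenyl)-6-(2-diazoacetyl)-4H-pyran-4-one | O=C(C=[N+]=[N-])c1cc(=O)cc(-c2ccc(Br)cc2)o1 | intermediate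
8 | ethoxyacetylene (ethyl ethynyl ether) | C#COCC | starting material
9 | 2-[6-(4-bromophenyl)-4-oxo-4H-pyran-2-yl]ethen-1-one, the pyranonylketene (not isolated) | O=C=Cc1cc(=O)cc(-c2ccc(Br)cc2)o1 | intermediate
10 | 4-[6-(4-bromophenyl)-4-oxo-4H-pyran-2-yl]-3-ethoxycyclobut-2-en-1-one (racemic, not isolated) | CCOC1=CC(=O)C1c1cc(=O)cc(-c2ccc(Br)cc2)o1 | intermediate
11 | (3E)-4-[6-(4-bromophenyl)-4-oxo-4H-pyran-2-yl]-3-ethoxybuta-1,3-dien-1-one, the dienylketene (not isolated) | O=C=C/C(OCC)=C\c1cc(=O)cc(-c2ccc(Br)cc2)o1 | intermediate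
12 | 2-(4-bromophenyl)-7-ethoxy-4aH-chromene-4,5-dione (racemic, not isolated) | CCOC1=CC(=O)C2C(=O)C=C(-c3ccc(Br)cc3)OC2=C1 | intermediate
13 | 2-(4-bromophenyl)-7-ethoxy-5-hydroxy-4H-chromen-4-one | CCOc1cc(O)c2c(c1)oc(-c1ccc(Br)cc1)cc2=O | intermediate
14 | 2-(4-bromophenyl)-5,7-dihydroxy-4H-chromen-4-one | Oc1cc(O)c2c(c1)oc(-c1ccc(Br)cc1)cc2=O | intermediate
15 | 5,7-bis(benzyloxy)-2-(4-bromophenyl)-4H-chromen-4-one | O=c1cc(-c2ccc(Br)cc2)oc2cc(OCc3ccccc3)cc(OCc3ccccc3)c12 | intermediate
16 | 2,6-dimethoxyhydroquinone (2,6-dimethoxybenzene-1,4-diol) | COc1cc(O)cc(OC)c1O | starting material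
17 | 1-(3,6-dihydroxy-2,4-dimethoxyphenyl)ethan-1-one | CC(=O)c1c(O)cc(OC)c(O)c1OC | intermediate
18 | 4-(benzyloxy)benzoic acid | OC(=O)c1ccc(OCc2ccccc2)cc1 | starting material
19 | 4-(benzyloxy)benzoyl chloride (not isolated) | ClC(=O)c1ccc(OCc2ccccc2)cc1 | intermediate
20 | 2-acetyl-3,5-dimethoxy-1,4-phenylene bis[4-(benzyloxy)benzoate] | CC(=O)c1c(OC(=O)c2ccc(OCc3ccccc3)cc2)cc(OC)c(OC(=O)c2ccc(OCc3ccccc3)cc2)c1OC | intermediate
21 | 3-{3-[4-(benzyloxy)phenyl]-3-oxopropanoyl}-4-hydroxy-2,6-dimethoxyphenyl 4-(benzyloxy)benzoate (not isolated) | O=C(CC(=O)c1c(O)cc(OC)c(OC(=O)c2ccc(OCc3ccccc3)cc2)c1OC)c1ccc(OCc2ccccc2)cc1 | intermediate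
22 | 2-[4-(benzyloxy)phenyl]-5,7-dimethoxy-4-oxo-4H-chromen-6-yl 4-(benzyloxy)benzoate | COc1cc2oc(-c3ccc(OCc4ccccc4)cc3)cc(=O)c2c(OC)c1OC(=O)c1ccc(OCc2ccccc2)cc1 | intermediate
23 | 2-[4-(benzyloxy)phenyl]-6-hydroxy-5,7-dimethoxy-4H-chromen-4-one | COc1cc2oc(-c3ccc(OCc4ccccc4)cc3)cc(=O)c2c(OC)c1O | intermediate
24 | 6-{4-[5,7-bis(benzyloxy)-4-oxo-4H-chromen-2-yl]phenoxy}-2-[4-(benzyloxy)phenyl]-5,7-dimethoxy-4H-chromen-4-one | COc1cc2oc(-c3ccc(OCc4ccccc4)cc3)cc(=O)c2c(OC)c1Oc1ccc(-c2cc(=O)c3c(OCc4ccccc4)cc(OCc4ccccc4)cc3o2)cc1 | intermediate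
25 | isocryptomerin, 6-[4-(5,7-dihydroxy-4-oxo-4H-chromen-2-yl)phenoxy]-5-hydroxy-2-(4-hydroxyphenyl)-7-methoxy-4H-chromen-4-one | COc1cc2oc(-c3ccc(O)cc3)cc(=O)c2c(O)c1Oc1ccc(-c2cc(=O)c3c(O)cc(O)cc3o2)cc1 | target

**Step count and risks**

Total steps: 11. Longest linear sequence: 7 steps (steps 1 to 5, then 10 and 11).

Step 3. Under irradiation the pyranone chromophore may enter photoreactions of its own, or the excited diazoketone may react through carbene pathways instead of rearranging, so that the ketene is formed or captured inefficiently. The fallback makes the same ketene in the dark. Setting out from 7, a silver-catalysed Wolff rearrangement in aqueous THF (PhCO2Ag, Et3N; Arndt–Eistert homologation) would give 2-[6-(4-bromophenyl)-4-oxo-4H-pyran-2-yl]acetic acid F1. Oxalyl chloride with catalytic DMF below room temperature would convert it into 2-[6-(4-bromophenyl)-4-oxo-4H-pyran-2-yl]acetyl chloride F2. Slow addition of Et3N to F2 and an excess of 8 in toluene at 0 °C would generate ketene 9 by dehydrochlorination; 9 would be taken up by 8 to give 10, and warming to 80 °C would carry 10 through 11 and 12 back to the route at 13.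

Step 10. Ligand exchange and reductive elimination at copper may be slow for a phenoxide flanked by two methoxy groups, so that hydrodebromination of the aryl bromide or oxidative degradation of the phenoxide competes. The fallback inverts the roles at copper and runs at room temperature. Setting out from 15, Miyaura borylation (B2pin2, PdCl2(dppf), KOAc, dioxane, 85 °C) would give 5,7-bis(benzyloxy)-2-[4-(4,4,5,5-tetramethyl-1,3,2-dioxaborolan-2-yl)phenyl]-4H-chromen-4-one F3. Oxidative cleavage of the pinacol ester (NaIO4, NH4OAc, acetone/H2O) would give {4-[5,7-bis(benzyloxy)-4-oxo-4H-chromen-2-yl]phenyl}boronic acid F4. A Chan–Lam coupling of F4 with 23 (Cu(OAc)2, pyridine, 4 Å molecular sieves, CH2Cl2, air, rt) would then form the same C–O bond by way of a trivalent copper aryl phenoxide and rejoin the route at 24.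

Step 11. Cleavage of the chelated 5-O-methyl ether may lag behind debenzylation, and forcing it may cause loss of the 7-O-methyl group or Friedel–Crafts benzylation of the electron-rich ring A'. The fallback separates the two events. Setting out from 24, hydrogenolysis (H2, Pd/C, THF/MeOH, rt) would remove the three benzyl groups and give 6-[4-(5,7-dihydroxy-4-oxo-4H-chromen-2-yl)phenoxy]-2-(4-hydroxyphenyl)-5,7-dimethoxy-4H-chromen-4-one F5. Chelation-directed demethylation of the 5-O-methyl ether of F5 with AlCl3 in MeCN at 60 °C would then give 25.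

**Further compounds**

F1 | step 3 | 2-[6-(4-bromophenyl)-4-oxo-4H-pyran-2-yl]acetic acid | OC(=O)Cc1cc(=O)cc(-c2ccc(Br)cc2)o1
F2 | step 3 | 2-[6-(4-bromophenyl)-4-oxo-4H-pyran-2-yl]acetyl chloride | ClC(=O)Cc1cc(=O)cc(-c2ccc(Br)cc2)o1
F3 | step 10 | 5,7-bis(benzyloxy)-2-[4-(4,4,5,5-tetramethyl-1,3,2-dioxaborolan-2-yl)phenyl]-4H-chromen-4-one | CC1(C)OB(c2ccc(-c3cc(=O)c4c(OCc5ccccc5)cc(OCc5ccccc5)cc4o3)cc2)OC1(C)C
F4 | step 10 | {4-[5,7-bis(benzyloxy)-4-oxo-4H-chromen-2-yl]phenyl}boronic acid | OB(O)c1ccc(-c2cc(=O)c3c(OCc4ccccc4)cc(OCc4ccccc4)cc3o2)cc1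
F5 | step 11 | 6-[4-(5,7-dihydroxy-4-oxo-4H-chromen-2-yl)phenoxy]-2-(4-hydroxyphenyl)-5,7-dimethoxy-4H-chromen-4-one | COc1cc2oc(-c3ccc(O)cc3)cc(=O)c2c(OC)c1Oc1ccc(-c2cc(=O)c3c(O)cc(O)cc3o2)cc1
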